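## The problem

Borregomycin E (13) is a planar indolo[2,3-a]carbazole. Two 6-chloroindole units are joined C2 to C2' (the C11a–C11b bond) and bridged C3 to C3' by the two-carbon unit C5–C6, each carbon of which carries a methoxy group. There is no stereocentre, and a twofold axis runs through the midpoints of C5–C6 and C11a–C11b, so nothing has to be controlled in space and every operation can be done on both halves at once. The hard part is the fully substituted ring C (C4b, C5, C6, C6a, C11a, C11b), which bears two nitrogen, two oxygen and two aryl substituents. The reliable annulations of 2,2'-biindoles deliver C5 and C6 as CH, and oxygenated two-carbon building blocks behave far less well. The aryl chlorides at C2 and C9 exclude dissolving metals, hydrogenolysis and warm organolithium reagents; the two NH groups must stay unalkylated; and the diamino-dialkoxy arene core is easily oxidised. The feature that opens the key step lies in the oxygen-free parent 8: ring C is an ortho-phenylenediamine (N11 on C11a, N12 on C11b) with C5 para to N11 and C6 para to N12. Loss of two electrons and both NH protons makes it an ortho-quinone diimine whose halves are 3-alkylidene-3H-indoles (N12=C11b–C4b=C5 and N11=C11a–C6a=C6). C5 and C6 are then the only hydrogen-bearing carbons conjugated with the C=N bonds.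

## Retrosynthesis

**13 from 14.** No skeletal bond is cut; two hydrogens are removed from N11 and N12 to give the quinone diimine 14. The target cannot be the resting point of an oxidative methoxylation, because it is more electron-rich than every compound before it. The diimine 14 is the natural end point, and the forward step is a plain two-electron reduction that the chlorides and ethers tolerate.

**14 from 8 and methanol (9).** The C5–O and C6–O bonds are cut. This removes both oxygens and leads back to the parent heterocycle 8, for which a short symmetric synthesis is available. Cutting O–CH3 instead would demand a 5,6-diol or 5,6-dione built during ring formation, and cutting C–C bonds of ring C with the oxygens in place leads to the longer routes discussed below. The forward reaction must functionalise two C–H positions, on ring C only, and must outrun coupling of oxidised intermediates.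

**8 from 5 and 6.** The C4b–C5 and C6–C6a bonds are cut, giving 6,6'-dichloro-2,2'-biindole (5) and a two-carbon bis-electrophile, (dimethylamino)acetaldehyde diethyl acetal (6). Both indole C3 positions are the nucleophiles, the symmetry of 5 removes any regiochemical question, and the leaving groups (ethanol, dimethylamine) set the aromatic oxidation level without an oxidant.

**5 from 4.** The two N–CO2tBu bonds are cut. The carbamates exist only to direct lithiation and are lost thermally without reagents.

**4 from two molecules of 2.** The C2–C2' bond (later C11a–C11b) is cut at the symmetry axis. Forward, the C2 anion 3 of the N-Boc indole is dimerised oxidatively, so the only carbon building block is 6-chloroindole.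

**2 from 1.** The N–Boc bond is cut to commercial 6-chloroindole (1), which already carries chlorine at the position that becomes C2 and C9.

## Roads not taken

**Alternative 1:** The cut is C5–C6. The forward key step is a carbene-catalysed intramolecular benzoin reaction of the di-Boc biindole dialdehyde A1 (triazolium salt, DBU, argon). The acyloin would tautomerise to the aromatic 5,6-diol A2, which still needs O-methylation and loss of both Boc groups.
- Merits: both oxygens arrive with their carbons, so there is no positional question, and benzoin closure of biaryl dialdehydes is an established reaction class. In certainty of oxygen placement this road is better than the chosen one.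
- Weak points: an indole-3-carbaldehyde is a vinylogous formamide and a poor partner for the carbene even with Boc on nitrogen. Closure forces the two carbamates on N11 and N12 into one plane. The nucleophilic catalyst and DBU can cleave indole carbamates. A2 is an air-sensitive catechol.
- Comparison: A1 must be made from 5 by double formylation and re-protection, so the route runs to about eight steps against six. The chosen plan sets against the better positional certainty a shorter sequence, no nitrogen protection after the biindole stage, and use of the free NH groups as the activating element.

**Alternative 2:** All of ring C is cut at once, with C4b–C11b, C5–C6 and C6a–C11a formed by intramolecular [2+2+2] cyclotrimerisation of the triyne A3 with RhCl(PPh3)3, giving the ditosyl compound A4.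
- Merits: three rings and the whole substitution pattern in one redox-neutral step, with the methoxy groups placed by the alkyne termini. In bond-forming economy of the key step it is clearly better.
- Weak points: A3 contains a 1,2-bis(sulfonamido)acetylene and two methoxyalkynes. Both are hydrolytically fragile, hard to prepare, and little tested in rhodium cyclotrimerisation. The two tosyl groups of A4 are crowded and must be removed without touching the aryl chlorides.
- Comparison: building A3 would alone take longer than the whole chosen route. The chosen plan offers simple, stable intermediates and a known ring synthesis, at the price of an untested oxidation.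

**Alternative 3:** The cuts are N12–C11b and C4b–C5. The aminoaryl alkyne A5 is treated with Ph3PAuNTf2 and p-toluenesulfonic acid: 5-endo hydroamination creates indole ring B, whose C3 is then captured by the oxocarbenium ion of the acetal, and loss of methanol gives the phenol A6.
- Merits: convergent, no oxidation of a finished electron-rich pentacycle, and the two oxygens emerge differentiated. That would be an advantage for unsymmetrical congeners.
- Weak points: for the symmetric target the differentiation is wasted and costs a methylation. An oxocarbenium ion next to a ketone is hard to generate. A5 needs two separately functionalised halves (3-acylation, C2 halogenation, Sonogashira coupling), so the target's symmetry goes unused.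
- Comparison: the chosen plan is shorter and exploits the symmetry throughout. What it lacks, and this road has, is a key step assembled from individually known elementary steps.

Key step: step 5

Remark: commercial LDA solution is assumed in step 2 and a divided cell in step 5; the target keeps the number 13 under which it first arises, as its sodium amide, in the anolyte of step 5 before it is isolated in step 6.

## Route

Step 1
Reactants: 1 6-chloro-1H-indole
Product: 2 tert-butyl 6-chloro-1H-indole-1-carboxylate
Conditions: Boc2O, DMAP (cat.), MeCN, rt
Reagents that add atoms: di-tert-butyl dicarbonate, CC(C)(C)OC(=O)OC(=O)OC(C)(C)C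
Why: DMAP-catalysed N-acylation of the indole nitrogen; the carbamate acidifies C2–H and directs the lithiation of step 2, and the aryl chloride is inert.

Step 2
Reactants: 2 tert-butyl 6-chloro-1H-indole-1-carboxylate (two molecules)
Product: 4 di-tert-butyl 6,6'-dichloro-[2,2'-biindole]-1,1'-dicarboxylate, via 2-lithio carbamate 3 (not isolated)
Conditions: LDA (LiN(iPr)2), THF, −78 °C; then anhydrous CuCl2, −78 °C to rt
Reagents that add atoms: none
Why: Carbamate-directed C2 lithiation of an N-Boc indole, then oxidative homocoupling of the aryllithium through an arylcopper species, divalent copper being reduced to monovalent copper; at −78 °C the C–Cl bonds and the carbamate are not attacked by the hindered amide base.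

Step 3
Reactants: 4 di-tert-butyl 6,6'-dichloro-[2,2'-biindole]-1,1'-dicarboxylate
Product: 5 6,6'-dichloro-1H,1'H-2,2'-biindole
Conditions: neat (or Ph2O), 180–190 °C, Ar
Reagents that add atoms: none
Why: Thermal cleavage of indole N-Boc groups (loss of 2-methylpropene, then decarboxylation of the carbamic acid) needs no reagent, spares the aryl chlorides, and keeps the electron-rich biindole away from acid and tert-butyl cations.

Step 4
Reactants: 5 6,6'-dichloro-1H,1'H-2,2'-biindole; 6 (dimethylamino)acetaldehyde diethyl acetal
Product: 8 2,9-dichloro-11,12-dihydroindolo[2,3-a]carbazole, via 5-(dimethylamino)-5,6-dihydro intermediate 7 (not isolated)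
Conditions: AcOH, reflux
Reagents that add atoms: none
Why: Double Friedel–Crafts annulation of a 2,2'-biindole: C3 attacks the oxocarbenium ion from 6, loss of ethanol and proton shift give an iminium ion that C3' captures in a six-membered Mannich closure to 7, and gramine-type loss of dimethylamine aromatises ring C; symmetry excludes regioisomers.

Step 5
Reactants: 8 2,9-dichloro-11,12-dihydroindolo[2,3-a]carbazole; 9 methanol
Product: 14 2,9-dichloro-5,6-dimethoxyindolo[2,3-a]carbazole (ortho-quinone diimine form), via 2,9-dichloroindolo[2,3-a]carbazole quinone diimine 10 (not isolated), via 2,9-dichloro-5-methoxy-11,12-dihydroindolo[2,3-a]carbazole 11 (not isolated), via 5-methoxy quinone diimine 12 (not isolated), via 2,9-dichloro-5,6-dimethoxy-11,12-dihydroindolo[2,3-a]carbazole 13 (not isolated)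
Conditions: graphite-felt anode, Pt cathode, divided cell; NaOMe (excess), LiClO4 (0.1 M), MeOH–THF 4:1, substrate ≤5 mM, 0 °C, Ar; controlled potential at the first anodic wave of the sodium amide of 8, at least 6 F/mol; then NH4Cl
Reagents that add atoms: sodium methoxide, [Na+].[O-]C (the nucleophile, in rapid exchange with methanol 9, which is the stoichiometric source of both methoxy groups)
Why: Proposed new method: in methanolic NaOMe 8 is partly present as its sodium amide, which should lose two electrons and the second NH proton at a potential well below that of neutral 8, giving the ortho-quinone diimine 10 whose halves are 3-alkylidene-3H-indoles; the closest known reaction type is the anodic oxidation of catechols in methanol to 4,5-dimethoxy-1,2-benzoquinones by Michael addition of methanol to the ortho-quinone, with gramine-type addition of nucleophiles to 3-alkylideneindolenines as the model for the bond-forming event. Methoxide adds to C5, the carbon end of the azadiene N12=C11b–C4b=C5, and a proton shift from C5 to nitrogen restores three aromatic rings in 11. The methoxy donor makes 11 easier to oxidise than 8, so it passes at once to 12, where C5 is a vinylogous imidate carbon whose ipso adduct can only revert, while C6, the end of N11=C11a–C6a=C6, is still a free acceptor and takes the second methoxide to give 13 as its amide. A last two-electron oxidation gives 14, which has no hydrogen left on ring C, so only reversible adducts can follow and the sequence should stop after six electrons. No ring is closed and no stereocentre is formed. The step needs C5 and C6 to react in preference to C3 and C8 and needs addition to outrun radical coupling: the first is secured because in the neutral diimines rings A and E keep their sextets and only ring C carbons are conjugated with the C=N bonds (the ring-fusion carbons C4b and C6a and the imine carbons C11a and C11b add methoxide only reversibly), the second is addressed by oxidising the amide at low potential, where the neutral radical is deprotonated and oxidised further before it can meet a partner, in dilute solution.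

Step 6
Reactants: 14 2,9-dichloro-5,6-dimethoxyindolo[2,3-a]carbazole (ortho-quinone diimine form)
Product: 13 2,9-dichloro-5,6-dimethoxy-11,12-dihydroindolo[2,3-a]carbazole (borregomycin E)
Conditions: Na2S2O4, THF–H2O (pH 7 phosphate buffer), rt, Ar
Reagents that add atoms: none
Why: Dithionite reduction of a quinone diimine to the diamine level, here the two indole NH groups; the gain of three aromatic rings (B, C, D) drives it, and aryl chlorides and methyl ethers are untouched.

## Compound list

1 | 6-chloro-1H-indole | Clc1ccc2cc[nH]c2c1 | starting material
2 | tert-butyl 6-chloro-1H-indole-1-carboxylate | CC(C)(C)OC(=O)n1ccc2ccc(Cl)cc21 | intermediate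
3 | tert-butyl 6-chloro-2-lithio-1H-indole-1-carboxylate | CC(C)(C)OC(=O)n1c([Li])cc2ccc(Cl)cc21 | intermediate
4 | di-tert-butyl 6,6'-dichloro-[2,2'-biindole]-1,1'-dicarboxylate | CC(C)(C)OC(=O)n1c(-c2cc3ccc(Cl)cc3n2C(=O)OC(C)(C)C)cc2ccc(Cl)cc21 | intermediate
5 | 6,6'-dichloro-1H,1'H-2,2'-biindole | Clc1ccc2cc(-c3cc4ccc(Cl)cc4[nH]3)[nH]c2c1 | intermediate
6 | (dimethylamino)acetaldehyde diethyl acetal (2,2-diethoxy-N,N-dimethylethanamine) | CCOC(CN(C)C)OCC | starting material
7 | 2,9-dichloro-N,N-dimethyl-5,6,11,12-tetrahydroindolo[2,3-a]carbazol-5-amine | CN(C)C1Cc2c([nH]c3cc(Cl)ccc23)-c2[nH]c3cc(Cl)ccc3c21 | intermediate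
8 | 2,9-dichloro-11,12-dihydroindolo[2,3-a]carbazole | Clc1ccc2c(c1)[nH]c1c2ccc2c3ccc(Cl)cc3[nH]c21 | intermediate
9 | methanol | CO | starting material
10 | 2,9-dichloroindolo[2,3-a]carbazole (ortho-quinone diimine form) | C1=C2c3ccc(Cl)cc3N=C2C2=Nc3cc(Cl)ccc3C2=C1 | intermediate
11 | 2,9-dichloro-5-methoxy-11,12-dihydroindolo[2,3-a]carbazole | COc1cc2c3ccc(Cl)cc3[nH]c2c2[nH]c3cc(Cl)ccc3c12 | intermediate
12 | 2,9-dichloro-5-methoxyindolo[2,3-a]carbazole (ortho-quinone diimine form) | COC1=C2c3ccc(Cl)cc3N=C2C2=Nc3cc(Cl)ccc3C2=C1 | intermediate
13 | 2,9-dichloro-5,6-dimethoxy-11,12-dihydroindolo[2,3-a]carbazole (borregomycin E) | COc1c(OC)c2c3ccc(Cl)cc3[nH]c2c2[nH]c3cc(Cl)ccc3c12 | target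
14 | 2,9-dichloro-5,6-dimethoxyindolo[2,3-a]carbazole (ortho-quinone diimine form) | COC1=C2c3ccc(Cl)cc3N=C2C2=Nc3cc(Cl)ccc3C2=C1OC | intermediate

Total steps: 6. Longest linear sequence: 6 steps (1 → 2 → 4 → 5 → 8 → 14 → 13).

## Least certain steps

**Step 5 (key step, new method).** The most likely failures are these:
- coupling of nitrogen-centred radicals or radical cations before the second electron is removed, with film formation on the anode;
- deposition of the sparingly soluble diimines on the felt;
- stalling at the monomethoxy stage;
- loss of a methyl group through attack of adventitious water on the vinylogous imidate.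

The fallback uses known chemistry, sets out from 5 and returns at 13. Friedel–Crafts acylation of both indole C3 positions of 5 with oxalyl chloride (THF, 0 °C to rt) should close ring C as 2,9-dichloro-11,12-dihydroindolo[2,3-a]carbazole-5,6-dione F1. Na2S2O4 reduction gives 2,9-dichloro-11,12-dihydroindolo[2,3-a]carbazole-5,6-diol F2. MeI and K2CO3 in acetone then etherify the phenols, which are far more acidic than the indole NH groups, to give 13.

**Step 2.** Oxidative coupling may be incomplete for the hindered ortho-carbamate arylcopper, and proton return or chlorine transfer from CuCl2 can compete. The fallback sets out from 2 and returns at 4. One portion of 2 is lithiated with LDA in the presence of B(OiPr)3 to give [1-(tert-butoxycarbonyl)-6-chloro-1H-indol-2-yl]boronic acid F3. A second portion is lithiated and quenched with iodine to give tert-butyl 6-chloro-2-iodo-1H-indole-1-carboxylate F4. Suzuki–Miyaura coupling (Pd(PPh3)4, Na2CO3, DME–H2O, 80 °C) joins them; the C–I bond reacts far faster than C–Cl.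

**Step 4.** Acid may oligomerise the biindole, or the sequence may stall at amine 7 through slow elimination. The fallback sets out from 4 and returns at 8. NBS brominates both C3 positions to give di-tert-butyl 3,3'-dibromo-6,6'-dichloro-[2,2'-biindole]-1,1'-dicarboxylate F5. Double Stille annulation with (Z)-1,2-bis(tributylstannyl)ethene (Pd(PPh3)4, toluene, 100 °C) gives di-tert-butyl 2,9-dichloroindolo[2,3-a]carbazole-11,12-dicarboxylate F6. Thermolysis as in step 3 removes the crowded carbamates.

**Step 6.** Hydrolytic demethylation of the diimine in the aqueous medium may precede reduction, and the product may re-oxidise in air during isolation. The fallback sets out from 14 and returns at 13 without a new compound. Compound 14 is not isolated; once the charge of step 5 has passed, the polarity of the working electrode is reversed and the diimine is reduced cathodically in the same dry methanolic solution, methanol being oxidised at the counter electrode, before neutralisation under argon.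

## Further compounds

F1 | step 5 | 2,9-dichloro-11,12-dihydroindolo[2,3-a]carbazole-5,6-dione | O=C1C(=O)c2c([nH]c3cc(Cl)ccc23)-c2[nH]c3cc(Cl)ccc3c21
F2 | step 5 | 2,9-dichloro-11,12-dihydroindolo[2,3-a]carbazole-5,6-diol | Oc1c(O)c2c3ccc(Cl)cc3[nH]c2c2[nH]c3cc(Cl)ccc3c12
F3 | step 2 | [1-(tert-butoxycarbonyl)-6-chloro-1H-indol-2-yl]boronic acid | CC(C)(C)OC(=O)n1c(B(O)O)cc2ccc(Cl)cc21
F4 | step 2 | tert-butyl 6-chloro-2-iodo-1H-indole-1-carboxylate | CC(C)(C)OC(=O)n1c(I)cc2ccc(Cl)cc21
F5 | step 4 | di-tert-butyl 3,3'-dibromo-6,6'-dichloro-[2,2'-biindole]-1,1'-dicarboxylate | CC(C)(C)OC(=O)n1c(-c2c(Br)c3ccc(Cl)cc3n2C(=O)OC(C)(C)C)c(Br)c2ccc(Cl)cc21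
F6 | step 4 | di-tert-butyl 2,9-dichloroindolo[2,3-a]carbazole-11,12-dicarboxylate | CC(C)(C)OC(=O)n1c2cc(Cl)ccc2c2ccc3c4ccc(Cl)cc4n(C(=O)OC(C)(C)C)c3c21
F0 | step 6 | none | none
A1 | alternative 1 | di-tert-butyl 6,6'-dichloro-3,3'-diformyl-[2,2'-biindole]-1,1'-dicarboxylate | CC(C)(C)OC(=O)n1c(-c2c(C=O)c3ccc(Cl)cc3n2C(=O)OC(C)(C)C)c(C=O)c2ccc(Cl)cc21
A2 | alternative 1 | di-tert-butyl 2,9-dichloro-5,6-dihydroxyindolo[2,3-a]carbazole-11,12-dicarboxylate | CC(C)(C)OC(=O)n1c2cc(Cl)ccc2c2c(O)c(O)c3c4ccc(Cl)cc4n(C(=O)OC(C)(C)C)c3c21
A3 | alternative 2 | N,N'-(ethyne-1,2-diyl)bis{N-[5-chloro-2-(methoxyethynyl)phenyl]-4-methylbenzenesulfonamide} | COC#Cc1ccc(Cl)cc1N(C#CN(c1cc(Cl)ccc1C#COC)S(=O)(=O)c1ccc(C)cc1)S(=O)(=O)c1ccc(C)cc1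
A4 | alternative 2 | 2,9-dichloro-5,6-dimethoxy-11,12-ditosylindolo[2,3-a]carbazole | COc1c(OC)c2c3ccc(Cl)cc3n(S(=O)(=O)c3ccc(C)cc3)c2c2n(S(=O)(=O)c3ccc(C)cc3)c3cc(Cl)ccc3c12
A5 | alternative 3 | 1-{2-[(2-amino-4-chlorophenyl)ethynyl]-6-chloro-1H-indol-3-yl}-2,2-dimethoxyethan-1-one | COC(OC)C(=O)c1c(C#Cc2ccc(Cl)cc2N)[nH]c2cc(Cl)ccc12
A6 | alternative 3 | 2,9-dichloro-5-methoxy-11,12-dihydroindolo[2,3-a]carbazol-6-ol | COc1c(O)c2c3ccc(Cl)cc3[nH]c2c2[nH]c3cc(Cl)ccc3c12
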